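Everything rests on building the benzene ring of the indole from a furan. The feature exploited is the substitution pattern of that ring: OH on C4 beside fusion atom C3a, Br on C7 beside C7a, and N1 on C7a. The precursor is a 3-bromofuran. Its C2 bears a methyl carbamate nitrogen linked through CH2–CH(dimethoxypyrimidinyl) to a terminal alkyne. One gold-catalysed isomerisation merges furan and alkyne. C3a–C7a and C4–C5 form, the furan oxygen migrates to C4, and the benzene ring and the five-membered nitrogen ring close together to give a 7-bromo-4-hydroxyindoline. Aromatisation and conversion of the pyrimidine ethers into the 4-amino-2-bromo pattern complete the target.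

Key step: step 7

Remark 1: the target has no stereocentre. The carbon that becomes indole C3 is stereogenic from the epoxide to the indoline stage and is flattened on aromatisation, so these compounds are carried as racemates.
Remark 2: the nitrogen is carried as a methyl and not a tert-butyl carbamate. A tert-butyl carbamate on a homopropargylic nitrogen can cyclise onto a gold-activated alkyne through its carbonyl oxygen with loss of isobutene. The methyl ester has no such exit and is removed later in the same operation as the pyrimidine O-methyl groups.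
Remark 3: the phenol is masked as a pivalate before the pyrimidine is halogenated. A free phenoxide on indole C4 lies within reach of pyrimidine C4 and would compete with ammonia.

Step 1
Reactants: 1 3-bromofuran-2-carboxylic acid
Product: 4 methyl (3-bromofuran-2-yl)carbamate, via acyl azide 2 (not isolated), via isocyanate 3 (not isolated)
Conditions: DPPA, Et3N, toluene, rt then 90 °C; MeOH, 65 °C
Reagents that add atoms: diphenylphosphoryl azide, [N-]=[N+]=NP(=O)(Oc1ccccc1)Oc1ccccc1; methanol, CO
Why: Curtius rearrangement: DPPA turns the acid into acyl azide 2, heating expels N2 with migration of the furyl carbon to nitrogen, and methanol adds to isocyanate 3 to give a 2-amidofuran of the isolable, carbamate-stabilised kind.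

Step 2
Reactants: 5 2,4-dimethoxypyrimidine-5-carbaldehyde
Product: 6 2,4-dimethoxy-5-(oxiran-2-yl)pyrimidine (racemic)
Conditions: Me3S+ I−, NaH, DMSO/THF, 0 °C to rt
Reagents that add atoms: trimethylsulfonium iodide, C[S+](C)C.[I-]
Why: Corey–Chaykovsky epoxidation: the unstabilised sulfonium ylide adds to the aldehyde much faster than to the alkoxypyrimidine ring and the betaine closes to the oxirane, whose stereocentre forms without control, so 6 is racemic.

Step 3
Reactants: 6 2,4-dimethoxy-5-(oxiran-2-yl)pyrimidine; 7 trimethylsilylacetylene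
Product: 10 2-(2,4-dimethoxypyrimidin-5-yl)-4-(trimethylsilyl)but-3-yn-1-ol (racemic), via lithium acetylide 8 (not isolated), via alkynylalane 9 (not isolated)
Conditions: 7 (3 equiv), n-BuLi, toluene, 0 °C; Et2AlCl, 0 °C to rt; then 6, toluene, −20 to 0 °C; aq. potassium sodium tartrate
Reagents that add atoms: none
Why: Epoxide opening by an alkynylalane: aluminium binds the oxirane oxygen and the alkynyl group is delivered to the carbon attached to pyrimidine C5, where the developing positive charge is stabilised by the ortho 4-OMe and para 2-OMe groups, to give the primary alcohol; excess alane in a non-coordinating solvent allows for reagent held by the ring nitrogens, and the stereocentre remains racemic.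

Step 4
Reactants: 10 2-(2,4-dimethoxypyrimidin-5-yl)-4-(trimethylsilyl)but-3-yn-1-ol
Product: 11 2-(2,4-dimethoxypyrimidin-5-yl)-4-(trimethylsilyl)but-3-yn-1-yl methanesulfonate (racemic)
Conditions: MsCl, Et3N, CH2Cl2, 0 °C
Reagents that add atoms: methanesulfonyl chloride, CS(=O)(=O)Cl
Why: Sulfonylation of a primary alcohol under standard conditions; a sulfonate is chosen over a halide because it favours substitution over elimination in the next step.

Step 5
Reactants: 4 methyl (3-bromofuran-2-yl)carbamate; 11 2-(2,4-dimethoxypyrimidin-5-yl)-4-(trimethylsilyl)but-3-yn-1-yl methanesulfonate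
Product: 13 methyl (3-bromofuran-2-yl)[2-(2,4-dimethoxypyrimidin-5-yl)-4-(trimethylsilyl)but-3-yn-1-yl]carbamate (racemic), via sodium carbamate salt 12 (not isolated)
Conditions: 4 (1.2 equiv), NaH (1.1 equiv), DMF, 0 °C; then 11, 0 °C to rt
Reagents that add atoms: none
Why: SN2 N-alkylation of a furan-2-ylcarbamate anion with a primary sulfonate, the usual way to tether 2-amidofurans and preferred here to a Mitsunobu reaction because this N–H is too weakly acidic for the betaine; NaH is kept just below the amount of 4 so that no stronger base than the carbamate anion meets the acidic propargylic C–H, and the silyl cap protects the alkyne terminus.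

Step 6
Reactants: 13 methyl (3-bromofuran-2-yl)[2-(2,4-dimethoxypyrimidin-5-yl)-4-(trimethylsilyl)but-3-yn-1-yl]carbamate
Product: 14 methyl (3-bromofuran-2-yl)[2-(2,4-dimethoxypyrimidin-5-yl)but-3-yn-1-yl]carbamate (racemic)
Conditions: K2CO3 (0.2 equiv), MeOH, 0 °C
Reagents that add atoms: none
Why: Carbonate-catalysed methanolysis of the C(sp)–Si bond, mild enough at 0 °C not to isomerise the doubly activated propargylic C–H to the allene, while exchange at the methyl carbamate in methanol is degenerate.

Step 7
Reactants: 14 methyl (3-bromofuran-2-yl)[2-(2,4-dimethoxypyrimidin-5-yl)but-3-yn-1-yl]carbamate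
Product: 17 methyl 7-bromo-3-(2,4-dimethoxypyrimidin-5-yl)-4-hydroxyindoline-1-carboxylate (racemic), via oxepine 15 (not isolated), via arene oxide 16 (not isolated)
Conditions: Ph3PAuNTf2 (5 mol %), CH2Cl2 (0.02 M), 4 Å molecular sieves, rt
Reagents that add atoms: none
Why: Proposed new method: the monovalent gold cation Ph3PAu+ activates the terminal alkyne, furan C2 (the carbon bearing nitrogen) bonds to the internal alkyne carbon in a 5-exo-dig closure that sets C3a–C7a and the five-membered nitrogen ring, and the cyclopropyl gold carbenoid so formed across furan C2=C3 unravels by cleavage of the furan C2–O bond to a Z-enal conjugated with a gold carbene. The aldehyde oxygen adds to the carbene carbon (future C4), gold departs, and oxepine 15 closes the six-membered ring by disrotatory 6π electrocyclisation (C4–C5) to arene oxide 16, which opens and loses the C4 proton to give phenol 17. The closest known reaction type is the gold-catalysed furan–yne phenol synthesis of furfuryl propargyl amines and ethers, which has the same three-atom tether but attaches it to the furan through carbon instead of nitrogen. No stereocentre is created, since C3 is already present as a racemate and the two epoxide carbons of 16 become aromatic. The step needs the oxirane of 16 to break at C5–O, which the carbamate nitrogen on C7a secures because it is para to C5 and stabilises the cation there, so that oxygen stays on C4; it also needs the alkyne to be taken by the furan alone, which the substrate secures by a methyl carbamate whose O-attack is reversible and by bromine blocking furan C3 against plain hydroarylation. Room temperature keeps out the thermal Diels–Alder pathway, which would leave oxygen on C5, and the non-nucleophilic NTf2 counter-ion avoids the HCl that a gold chloride could release onto the acid-sensitive amidofuran.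

Step 8
Reactants: 17 methyl 7-bromo-3-(2,4-dimethoxypyrimidin-5-yl)-4-hydroxyindoline-1-carboxylate
Product: 18 methyl 7-bromo-3-(2,4-dimethoxypyrimidin-5-yl)-4-(pivaloyloxy)indoline-1-carboxylate (racemic)
Conditions: PivCl, Et3N, DMAP (cat.), CH2Cl2, 0 °C to rt
Reagents that add atoms: pivaloyl chloride, CC(C)(C)C(=O)Cl
Why: DMAP-catalysed O-acylation of the phenol; the hindered ester keeps this oxygen from being phosphorylated in step 11 and from closing a six-membered cyclic ether onto pyrimidine C4 in step 12.

Step 9
Reactants: 18 methyl 7-bromo-3-(2,4-dimethoxypyrimidin-5-yl)-4-(pivaloyloxy)indoline-1-carboxylate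
Product: 20 7-bromo-3-(2,4-dioxo-1,2,3,4-tetrahydropyrimidin-5-yl)indolin-4-yl pivalate (racemic), via tris-silylated intermediate 19 (not isolated)
Conditions: Me3SiCl, NaI (6 equiv each), MeCN, 60 °C, slow N2 stream; then MeOH
Reagents that add atoms: none
Why: Silyl iodide dealkylation: Me3SiI made in the flask silylates the pyrimidine and the carbamate carbonyl, iodide removes all three O-methyl groups by SN2 to give 19, and methanolysis then releases the uracil and, after loss of CO2, the free indoline N–H, while the aryl pivalate offers no O-alkyl bond to cleave; the N2 stream carries off MeI before it can N-methylate.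

Step 10
Reactants: 20 7-bromo-3-(2,4-dioxo-1,2,3,4-tetrahydropyrimidin-5-yl)indolin-4-yl pivalate
Product: 21 7-bromo-3-(2,4-dioxo-1,2,3,4-tetrahydropyrimidin-5-yl)-1H-indol-4-yl pivalate
Conditions: DDQ (1.05 equiv), THF, rt
Reagents that add atoms: none
Why: Quinone dehydrogenation of an N–H indoline (hydride abstraction next to nitrogen, then loss of the C3 proton), driven by formation of the aromatic indole and mild enough for uracil, ester and aryl bromide; the only stereocentre disappears here.

Step 11
Reactants: 21 7-bromo-3-(2,4-dioxo-1,2,3,4-tetrahydropyrimidin-5-yl)-1H-indol-4-yl pivalate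
Product: 22 7-bromo-3-(2,4-dibromopyrimidin-5-yl)-1H-indol-4-yl pivalate
Conditions: POBr3 (4 equiv), toluene, 100 °C; then ice, aq. NaHCO3
Reagents that add atoms: phosphorus oxybromide, O=P(Br)(Br)Br
Why: Deoxybromination of a uracil with POBr3 (O-phosphorylation of each lactam, then addition–elimination by bromide at C2 and C4), the standard access to 2,4-dibromopyrimidines; the pivalate is inert and any N–P bond at the indole is hydrolysed in the quench.

Step 12
Reactants: 22 7-bromo-3-(2,4-dibromopyrimidin-5-yl)-1H-indol-4-yl pivalate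
Product: 24 3-(4-amino-2-bromopyrimidin-5-yl)-7-bromo-1H-indol-4-ol, via aminopyrimidine pivalate 23 (not isolated)
Conditions: NH3 (0.5 M in 1,4-dioxane, excess), sealed tube, rt to 40 °C; then 7 M NH3 in MeOH, 40 °C
Reagents that add atoms: ammonia, N
Why: SNAr amination of a 2,4-dihalopyrimidine, which favours C4 because the adduct there spreads its charge over both ring nitrogens in a para-quinoid form; in aprotic dioxane the hindered pivalate should outlast this stage, and methanolic ammonia then removes it by aminolysis once the new 4-amino group has deactivated C2–Br.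

Compound list
1 | 3-bromofuran-2-carboxylic acid | OC(=O)c1occc1Br | starting material
2 | 3-bromofuran-2-carbonyl azide | [N-]=[N+]=NC(=O)c1occc1Br | intermediate
3 | 3-bromo-2-isocyanatofuran | O=C=Nc1occc1Br | intermediate
4 | methyl (3-bromofuran-2-yl)carbamate | COC(=O)Nc1occc1Br | intermediate
5 | 2,4-dimethoxypyrimidine-5-carbaldehyde | COc1ncc(C=O)c(OC)n1 | starting material
6 | 2,4-dimethoxy-5-(oxiran-2-yl)pyrimidine, racemic | COc1ncc(C2CO2)c(OC)n1 | intermediate
7 | trimethylsilylacetylene | C#C[Si](C)(C)C | starting material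
8 | lithium (trimethylsilyl)acetylide | [Li]C#C[Si](C)(C)C | intermediate
9 | diethyl[(trimethylsilyl)ethynyl]aluminium | CC[Al](CC)C#C[Si](C)(C)C | intermediate
10 | 2-(2,4-dimethoxypyrimidin-5-yl)-4-(trimethylsilyl)but-3-yn-1-ol, racemic | OCC(C#C[Si](C)(C)C)c1cnc(OC)nc1OC | intermediate
11 | 2-(2,4-dimethoxypyrimidin-5-yl)-4-(trimethylsilyl)but-3-yn-1-yl methanesulfonate, racemic | CS(=O)(=O)OCC(C#C[Si](C)(C)C)c1cnc(OC)nc1OC | intermediate
12 | sodium salt of methyl (3-bromofuran-2-yl)carbamate | [Na+].COC(=O)[N-]c1occc1Br | intermediate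
13 | methyl (3-bromofuran-2-yl)[2-(2,4-dimethoxypyrimidin-5-yl)-4-(trimethylsilyl)but-3-yn-1-yl]carbamate, racemic | COC(=O)N(CC(C#C[Si](C)(C)C)c1cnc(OC)nc1OC)c1occc1Br | intermediate
14 | methyl (3-bromofuran-2-yl)[2-(2,4-dimethoxypyrimidin-5-yl)but-3-yn-1-yl]carbamate, racemic (key-step precursor) | COC(=O)N(CC(C#C)c1cnc(OC)nc1OC)c1occc1Br | intermediate
15 | oxepine valence tautomer: 2,3-dihydro-1H-oxepino[3,4-b]pyrrole with N-CO2Me, 3-(2,4-dimethoxypyrimidin-5-yl) and Br on the ring carbon next to the N-bearing fusion atom | COC(=O)N1CC(c2cnc(OC)nc2OC)C2=COC=CC(Br)=C12 | intermediate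
16 | methyl 7-bromo-3-(2,4-dimethoxypyrimidin-5-yl)-4,5-epoxy-4,5-dihydroindoline-1-carboxylate (transient; configuration of the epoxide relative to C3 not defined) | COC(=O)N1CC(c2cnc(OC)nc2OC)C2=C1C(Br)=CC1OC21 | intermediate
17 | methyl 7-bromo-3-(2,4-dimethoxypyrimidin-5-yl)-4-hydroxyindoline-1-carboxylate, racemic (key-step product) | COC(=O)N1CC(c2cnc(OC)nc2OC)c2c(O)ccc(Br)c21 | intermediate
18 | methyl 7-bromo-3-(2,4-dimethoxypyrimidin-5-yl)-4-(pivaloyloxy)indoline-1-carboxylate, racemic | COC(=O)N1CC(c2cnc(OC)nc2OC)c2c(OC(=O)C(C)(C)C)ccc(Br)c21 | intermediate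
19 | trimethylsilyl 3-[2,4-bis(trimethylsilyloxy)pyrimidin-5-yl]-7-bromo-4-(pivaloyloxy)indoline-1-carboxylate, racemic | C[Si](C)(C)OC(=O)N1CC(c2cnc(O[Si](C)(C)C)nc2O[Si](C)(C)C)c2c(OC(=O)C(C)(C)C)ccc(Br)c21 | intermediate
20 | 7-bromo-3-(2,4-dioxo-1,2,3,4-tetrahydropyrimidin-5-yl)indolin-4-yl pivalate, racemic | O=c1[nH]cc(C2CNc3c(Br)ccc(OC(=O)C(C)(C)C)c32)c(=O)[nH]1 | intermediate
21 | 7-bromo-3-(2,4-dioxo-1,2,3,4-tetrahydropyrimidin-5-yl)-1H-indol-4-yl pivalate | O=c1[nH]cc(-c2c[nH]c3c(Br)ccc(OC(=O)C(C)(C)C)c23)c(=O)[nH]1 | intermediate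
22 | 7-bromo-3-(2,4-dibromopyrimidin-5-yl)-1H-indol-4-yl pivalate | CC(C)(C)C(=O)Oc1ccc(Br)c2[nH]cc(-c3cnc(Br)nc3Br)c12 | intermediate
23 | 3-(4-amino-2-bromopyrimidin-5-yl)-7-bromo-1H-indol-4-yl pivalate | CC(C)(C)C(=O)Oc1ccc(Br)c2[nH]cc(-c3cnc(Br)nc3N)c12 | intermediate
24 | 3-(4-amino-2-bromopyrimidin-5-yl)-7-bromo-1H-indol-4-ol (CNP0304210.0) | Nc1nc(Br)ncc1-c1c[nH]c2c(Br)ccc(O)c12 | target

Total number of steps: 12. Longest linear sequence: 11 steps (steps 2 to 12, from aldehyde 5). Step 1 is the short furan branch that joins in step 5.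

Steps most likely to fail

Step 7 (key step). Several things may go wrong:
- The gold cation may bind to the pyrimidine nitrogens, so that turnover stops.
- Traces of water may hydrate the alkyne.
- The electron-rich amidofuran may decompose.
- The arene oxide may open in the other direction.

The fallback is a Fischer indole synthesis. It sets out from epoxide 6 and comes back at 21. A Meinwald rearrangement (BF3·OEt2 cat., CH2Cl2, −20 °C) would turn 6 into 2-(2,4-dimethoxypyrimidin-5-yl)acetaldehyde F1. This is condensed with purchased (2-bromo-5-methoxyphenyl)hydrazine hydrochloride (NaOAc, EtOH) to 2-(2,4-dimethoxypyrimidin-5-yl)acetaldehyde (2-bromo-5-methoxyphenyl)hydrazone F2. Fischer indolisation (ZnCl2, AcOH, 80 °C) can engage only the one free ortho carbon, which lies next to the methoxy group. It should therefore give 7-bromo-3-(2,4-dimethoxypyrimidin-5-yl)-4-methoxy-1H-indole F3, with bromine on C7 and oxygen on C4. Partial loss of pyrimidine methyl groups in the acid is harmless, because BBr3 (CH2Cl2, −78 °C to rt) then removes all three. The product is 5-(7-bromo-4-hydroxy-1H-indol-3-yl)pyrimidine-2,4(1H,3H)-dione F4. Pivaloylation of the phenol (PivCl, pyridine, 0 °C) gives 21; any N-acylated uracil is hydrolysed on work-up.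

Step 5. What may go wrong: β-elimination of methanesulfonate across the CH–CH2 bond, helped by the acidic propargylic and benzylic hydrogen, may outrun substitution. Base-induced alkyne-to-allene isomerisation is a second danger.

The fallback makes the two N–C bonds in the opposite order. It sets out from mesylate 11 and comes back at 13. Azide, a nucleophile of negligible basicity, displaces the sulfonate (NaN3, DMF, 40 °C). This gives 5-[1-azido-4-(trimethylsilyl)but-3-yn-2-yl]-2,4-dimethoxypyrimidine F5. Staudinger reduction (PPh3, THF/H2O) gives 2-(2,4-dimethoxypyrimidin-5-yl)-4-(trimethylsilyl)but-3-yn-1-amine F6. ClCO2Me with Et3N then gives methyl [2-(2,4-dimethoxypyrimidin-5-yl)-4-(trimethylsilyl)but-3-yn-1-yl]carbamate F7. A Goldberg amidation with purchased 2,3-dibromofuran (CuI, N,N'-dimethylethylenediamine, K3PO4, toluene, 100 °C) should take the more reactive C2–Br next to the ring oxygen. It forms the furan C2–N bond and gives 13.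

Step 3. What may go wrong: the ring nitrogens may sequester the alane, so that regiocontrol drifts towards the terminal carbon. A Lewis-acid-induced 1,2-hydride shift of the oxirane may also occur before the alkynyl group is transferred.

The fallback fixes the regiochemistry by conjugate addition. It sets out from aldehyde 5 and alkyne 7 and comes back at 13, bypassing 6, 10 and 11. Knoevenagel condensation of 5 with Meldrum's acid (piperidinium acetate cat., EtOH) gives 5-[(2,4-dimethoxypyrimidin-5-yl)methylidene]-2,2-dimethyl-1,3-dioxane-4,6-dione F8. Alkyne 7 and EtMgBr give [(trimethylsilyl)ethynyl]magnesium bromide F9. This adds 1,4 (THF, 0 °C; dilute HCl quench) to give 5-[1-(2,4-dimethoxypyrimidin-5-yl)-3-(trimethylsilyl)prop-2-yn-1-yl]-2,2-dimethyl-1,3-dioxane-4,6-dione F10. Heating in DMF/H2O (100 °C) gives 3-(2,4-dimethoxypyrimidin-5-yl)-5-(trimethylsilyl)pent-4-ynoic acid F11. A Hunsdiecker-type iododecarboxylation (PhI(OAc)2, I2, visible light, CH2Cl2) gives 5-[1-iodo-4-(trimethylsilyl)but-3-yn-2-yl]-2,4-dimethoxypyrimidine F12. This iodide alkylates sodium salt 12 under the conditions of step 5 to give 13.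

Further compounds
F1 | step 7 | 2-(2,4-dimethoxypyrimidin-5-yl)acetaldehyde | COc1ncc(CC=O)c(OC)n1
F2 | step 7 | 2-(2,4-dimethoxypyrimidin-5-yl)acetaldehyde (2-bromo-5-methoxyphenyl)hydrazone | COc1ccc(Br)c(NN=CCc2cnc(OC)nc2OC)c1
F3 | step 7 | 7-bromo-3-(2,4-dimethoxypyrimidin-5-yl)-4-methoxy-1H-indole | COc1ccc(Br)c2[nH]cc(-c3cnc(OC)nc3OC)c12
F4 | step 7 | 5-(7-bromo-4-hydroxy-1H-indol-3-yl)pyrimidine-2,4(1H,3H)-dione | O=c1[nH]cc(-c2c[nH]c3c(Br)ccc(O)c23)c(=O)[nH]1
F5 | step 5 | 5-[1-azido-4-(trimethylsilyl)but-3-yn-2-yl]-2,4-dimethoxypyrimidine, racemic | [N-]=[N+]=NCC(C#C[Si](C)(C)C)c1cnc(OC)nc1OC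
F6 | step 5 | 2-(2,4-dimethoxypyrimidin-5-yl)-4-(trimethylsilyl)but-3-yn-1-amine, racemic | NCC(C#C[Si](C)(C)C)c1cnc(OC)nc1OC
F7 | step 5 | methyl [2-(2,4-dimethoxypyrimidin-5-yl)-4-(trimethylsilyl)but-3-yn-1-yl]carbamate, racemic | COC(=O)NCC(C#C[Si](C)(C)C)c1cnc(OC)nc1OC
F8 | step 3 | 5-[(2,4-dimethoxypyrimidin-5-yl)methylidene]-2,2-dimethyl-1,3-dioxane-4,6-dione | COc1ncc(C=C2C(=O)OC(C)(C)OC2=O)c(OC)n1
F9 | step 3 | [(trimethylsilyl)ethynyl]magnesium bromide | C[Si](C)(C)C#C[Mg]Br
F10 | step 3 | 5-[1-(2,4-dimethoxypyrimidin-5-yl)-3-(trimethylsilyl)prop-2-yn-1-yl]-2,2-dimethyl-1,3-dioxane-4,6-dione, racemic | COc1ncc(C(C#C[Si](C)(C)C)C2C(=O)OC(C)(C)OC2=O)c(OC)n1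
F11 | step 3 | 3-(2,4-dimethoxypyrimidin-5-yl)-5-(trimethylsilyl)pent-4-ynoic acid, racemic | COc1ncc(C(CC(=O)O)C#C[Si](C)(C)C)c(OC)n1
F12 | step 3 | 5-[1-iodo-4-(trimethylsilyl)but-3-yn-2-yl]-2,4-dimethoxypyrimidine, racemic | COc1ncc(C(CI)C#C[Si](C)(C)C)c(OC)n1
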